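**Task.** I looked for the peak of target.

- north-west: substrate 2 mM; the very flask that is asked about, followed so far
- flask: substrate 2.0 mM; time 2.5 min

north-west run (percent of the substrate charged)

| time / s | target / % | substrate / % |
|---|---|---|
| 15.0 | 11.5 | 68.7 |
| 20.0 | 13.7 | 61.7 |
| 25.0 | 16.3 | 53.8 |
| 40.0 | 19.6 | 39.4 |
| 50.0 | 22.6 | 32.5 |
| 60.0 | 23.0 | 26.6 |
| 80.0 | 23.4 | 19.6 |

(each reading ± 0.5 percentage points)

- time up to 2.5 min at which target stands highest
- the amount of target, in percent of the substrate charged, at that time

- the earlier runs were read with a standard deviation of 0.5 percentage points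

**The rule.** I took target as made at a making constant times substrate and lost at a loss constant times target, the usual consecutive-reaction maximum. Target stands still when target over substrate equals the balance ratio, the making constant over the loss constant.

**Reading it.** The first reading gave a making constant of 0.00909 s⁻¹. From 50.0 s to 80.0 s, target rose 0.8 points, against a scatter of 0.5 points per reading. That is 2.67 × 10⁻⁴ s⁻¹ of the charge. The mean of those two readings was 23.0% for target and 26.1% for substrate. So the balance ratio 0.995 came out.

**Bracket.** Target over substrate read 0.865 at 60.0 s and 1.19 at 80.0 s. With the rise taken as flat, the ratio was 0.883, which these two readings put by interpolation at 1.02 min. With the rise doubled, it was 1.14, interpolated to 1.28 min. I committed to 1.13 min and about 23.0%, the mean target read above.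

**Forecast.** It gave 1.35 min and 23.7%, saying “The maximum comes where formation” equals loss. Its time lay later than the upper end of my bracket.

**The flask.** Target peaked at 1.08 min with 23.0%, inside my bracket. There substrate stood at 24.9% and target at 23.0%, a ratio of 0.924.

    target → over-reaction product (k = 0.0120 s⁻¹)
    intermediate A → side product (k = 0.0110 s⁻¹)
    2 substrate → self-condensation product (k = 0.840 M⁻¹ s⁻¹)
    intermediate B ⇌ intermediate C (K = 2.10, k = 0.0160 s⁻¹)
    substrate → intermediate A (k = 0.0110 s⁻¹)
    intermediate A → target (k = 0.700 s⁻¹)
    substrate ⇌ intermediate B (K = 1.40, k = 0.0120 s⁻¹)

The neighbour flask left until 1.5 min ended with target over substrate at 1.32, higher than the balance ratio 0.995. So it should stand past its peak, and its target ended at 21.9%, under its highest 23.0%.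

The earlier runs and the new flask are simulated for an exercise; noise was put on by code.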